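## Retrosynthetic overview

- Numbering runs from the carboxyl carbon C1 to the phenyl-bearing C15. The last cuts are the C1 methyl ester and the 10E alkene, made by Julia–Kocienski olefination of a C10 aldehyde with a C11–C15 styryl tetrazolyl sulfone.
- The strategy rests on the 1,2-dioxolane (C3, C4, C5 and the two oxygens), in which C3 and C5 are both fully substituted, oxygen-bearing carbons. The ring is cut at C4–C5 and C3–O into a C5 peroxycarbenium ion (from a silylperoxy methyl ketal of a methyl ketone) and the 1,1-disubstituted alkene of methyl 3-methylbut-3-enoate (C1–C4 plus the C3 methyl).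
- The ketal (C5–C10) comes from (4R)-4-methyl-7-silyloxyheptan-2-one through its methyl enol ether, ozonolysis in methanol and O-silylation. C7 is set by copper/Josiphos-catalysed conjugate addition of a 3-silyloxypropyl Grignard reagent to (E)-pent-3-en-2-one.
- Only one ring is formed, the dioxolane in step 5. Both side-chain alkenes are introduced after it, so that no other alkene competes for the cation.

Key step: step 5

Assumption: the (S,Rp) antipode of the Josiphos ligand is taken to direct the alkyl group to the enone face that gives (4R)-4; both antipodes are sold, so the other is used if the first run shows the opposite sense.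

## Route

Step 1
Reactants: 1 (E)-pent-3-en-2-one; 2 (3-bromopropoxy)(tert-butyl)dimethylsilane
Product: 4 (4R)-7-[(tert-butyldimethylsilyl)oxy]-4-methylheptan-2-one, via Grignard reagent 3 (not isolated)
Conditions: Mg, Et2O, rt; then CuBr·SMe2 (5 mol %), (S)-1-[(Rp)-2-(diphenylphosphino)ferrocenyl]ethyldicyclohexylphosphine (C36H44FeP2, 6 mol %), tBuOMe, −75 °C, slow addition of 1; NH4Cl aq
Reagents that add atoms: none
Why: Copper-catalysed enantioselective conjugate addition of a Grignard reagent to a linear enone, in which the chiral copper–diphosphine complex selects the enone face and so sets C7 (C4 of 4) as R, while the primary silyl ether is inert to the organomagnesium reagent at −75 °C.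

Step 2
Reactants: 4 (4R)-7-[(tert-butyldimethylsilyl)oxy]-4-methylheptan-2-one
Product: 5 tert-butyl{[(4R)-7-methoxy-4,6-dimethylhept-6-en-1-yl]oxy}dimethylsilane (E/Z mixture)
Conditions: MeOCH2PPh3Cl, KOtBu, THF, 0 °C; then 4, 0 °C → rt; Et3N-deactivated silica
Reagents that add atoms: (methoxymethyl)triphenylphosphonium chloride, COC[P+](c1ccccc1)(c1ccccc1)c1ccccc1.[Cl-]
Why: Wittig reaction of the methyl ketone with (methoxymethylene)triphenylphosphorane should give the methyl enol ether, chosen because its ozonolysis is regiochemically unambiguous, and C7 is β to the carbonyl group and cannot epimerise.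

Step 3
Reactants: 5 tert-butyl{[(4R)-7-methoxy-4,6-dimethylhept-6-en-1-yl]oxy}dimethylsilane
Product: 7 tert-butyl{[(4R)-6-hydroperoxy-6-methoxy-4-methylheptyl]oxy}dimethylsilane (both ketal epimers), via carbonyl oxide 6 (not isolated)
Conditions: O3, CH2Cl2/MeOH (4:1), NaHCO3, −78 °C; N2 purge; no reductive work-up; concentration below 25 °C
Reagents that add atoms: ozone, [O-][O+]=O; methanol, CO
Why: Ozonolysis with Criegee fragmentation, in which the primary ozonide of an enol ether cleaves so that the alkoxy carbon leaves as methyl formate and the ketone O-oxide 6 forms at C5, where methanol traps it as the α-methoxy hydroperoxide with the O–O bond kept.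

Step 4
Reactants: 7 tert-butyl{[(4R)-6-hydroperoxy-6-methoxy-4-methylheptyl]oxy}dimethylsilane
Product: 8 tert-butyl{[(4R)-6-methoxy-4-methyl-6-(triethylsilylperoxy)heptyl]oxy}dimethylsilane (both ketal epimers)
Conditions: Et3SiCl, imidazole, DMF, 0 °C
Reagents that add atoms: chlorotriethylsilane, CC[Si](Cl)(CC)CC
Why: O-Silylation of the acidic hydroperoxide under imidazole catalysis should give the triethylsilyl peroxide, whose silyl group is the one expelled from oxygen in the ring closure, and the mixed ketal is stable to these mildly basic conditions.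

Step 5
Reactants: 8 tert-butyl{[(4R)-6-methoxy-4-methyl-6-(triethylsilylperoxy)heptyl]oxy}dimethylsilane; 9 methyl 3-methylbut-3-enoate
Product: 12 methyl 2-[(3R,5R)-5-{(2R)-5-[(tert-butyldimethylsilyl)oxy]-2-methylpentyl}-3,5-dimethyl-1,2-dioxolan-3-yl]acetate, via peroxycarbenium ion 10 (not isolated), via tertiary carbocation 11 (not isolated)
Conditions: 9 (3 equiv), SnCl4 (1.5 equiv), CH2Cl2, −78 → −40 °C; NaHCO3 aq; silica chromatography, then preparative HPLC
Reagents that add atoms: none
Why: SnCl4 removes the methoxy group of 8 to give the peroxycarbenium ion 10, the unsubstituted CH2 terminus of 9 attacks its C5 (bond C4–C5, Markovnikov sense) so that the charge moves to tertiary C3 in 11, and the silylated peroxy oxygen then closes on C3 (bond C3–O) with loss of Et3SiCl. The closest known reaction type is the Lewis acid-mediated annulation of triethylsilylperoxy ketals with simple alkenes to 1,2-dioxolanes, a stepwise cationic (3+2) process akin to allylsilane annulations of oxocarbenium ions. The dioxolane ring closes by capture of a free tertiary carbocation by oxygen through a five-membered transition state, formally 5-endo at the cationic carbon but not subject to the usual stereoelectronic bar because the acceptor is an empty p orbital. C7 is carried in unchanged from 4, C5 is fixed by the face of 10 that the alkene attacks and C3 by the face of 11 that the oxygen reaches; the remote C7 methyl group and the small methyl-versus-methylene difference at C5 and C3 are expected to bias neither choice strongly, so the four C3/C5 isomers should form in comparable amounts and (3R,5R)-12 is separated by chromatography and preparative HPLC, its 3,5-cis-dimethyl relationship to be confirmed by NOE and its 5,7 relationship by carrying each cis isomer forward and comparing with the data of the target. What the substrate does secure is regio- and chemoselectivity: the 1,1-disubstituted alkene can only place the charge on its substituted carbon, both ring carbinol carbons are tertiary so that each cationic stage is stabilised and the product peroxide has no α-hydrogen, and the chain end is a silyl ether so that no second alkene competes for C5. An excess of 9 and more than one equivalent of SnCl4 are used because the ester group lowers the nucleophilicity of the alkene and binds part of the Lewis acid.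

Step 6
Reactants: 12 methyl 2-[(3R,5R)-5-{(2R)-5-[(tert-butyldimethylsilyl)oxy]-2-methylpentyl}-3,5-dimethyl-1,2-dioxolan-3-yl]acetate
Product: 13 methyl 2-{(3R,5R)-5-[(2R)-5-hydroxy-2-methylpentyl]-3,5-dimethyl-1,2-dioxolan-3-yl}acetate
Conditions: HF·pyridine, pyridine, THF, 0 °C → rt
Reagents that add atoms: none
Why: Fluoride-mediated cleavage of the primary silyl ether under buffered, non-basic conditions, to which the methyl ester and a dialkyl peroxide without α-hydrogen are inert.

Step 7
Reactants: 13 methyl 2-{(3R,5R)-5-[(2R)-5-hydroxy-2-methylpentyl]-3,5-dimethyl-1,2-dioxolan-3-yl}acetate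
Product: 14 methyl 2-{(3R,5R)-3,5-dimethyl-5-[(2R)-2-methyl-5-oxopentyl]-1,2-dioxolan-3-yl}acetate
Conditions: Dess–Martin periodinane, NaHCO3, CH2Cl2, 0 °C → rt; used at once
Reagents that add atoms: none
Why: Dess–Martin oxidation of the primary alcohol to the C10 aldehyde under buffered neutral conditions that neither reduce the O–O bond nor enolise the β-peroxy ester.

Step 8
Reactants: 15 1-phenylprop-2-en-1-ol (racemic)
Product: 16 ethyl (4E)-5-phenylpent-4-enoate
Conditions: MeC(OEt)3 (5 equiv), EtCO2H (cat.), 140 °C, EtOH distilled off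
Reagents that add atoms: triethyl orthoacetate, CC(OCC)(OCC)OCC
Why: Johnson–Claisen rearrangement of the ketene acetal through a chair transition state with the phenyl group pseudo-equatorial should give the conjugated E styrene (C14=C15), and the carbinol stereocentre is destroyed so the racemic alcohol serves.

Step 9
Reactants: 16 ethyl (4E)-5-phenylpent-4-enoate
Product: 17 (4E)-5-phenylpent-4-en-1-ol
Conditions: LiAlH4, THF, 0 °C; H2O, 15% NaOH aq, H2O
Reagents that add atoms: none
Why: Hydride reduction of the ester to the primary alcohol with LiAlH4, which leaves the unactivated styrenyl alkene untouched at 0 °C.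

Step 10
Reactants: 17 (4E)-5-phenylpent-4-en-1-ol
Product: 18 1-phenyl-5-{[(4E)-5-phenylpent-4-en-1-yl]sulfanyl}-1H-tetrazole
Conditions: 1-phenyl-1H-tetrazole-5-thiol, PPh3, DIAD, THF, 0 °C → rt
Reagents that add atoms: 1-phenyl-1H-tetrazole-5-thiol, Sc1nnnn1-c1ccccc1
Why: Mitsunobu reaction of the primary alcohol with the acidic tetrazole thiol gives the thioether by SN2 displacement of the oxyphosphonium group.

Step 11
Reactants: 18 1-phenyl-5-{[(4E)-5-phenylpent-4-en-1-yl]sulfanyl}-1H-tetrazole
Product: 19 1-phenyl-5-{[(4E)-5-phenylpent-4-en-1-yl]sulfonyl}-1H-tetrazole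
Conditions: (NH4)6Mo7O24·4H2O (10 mol %), 30% H2O2, EtOH, 0 °C → rt
Reagents that add atoms: hydrogen peroxide, OO
Why: Molybdate-catalysed oxidation of the sulfide to the sulfone with H2O2, in which the peroxomolybdate oxidant is electrophilic toward sulfur and should leave the styrene unepoxidised.

Step 12
Reactants: 14 methyl 2-{(3R,5R)-3,5-dimethyl-5-[(2R)-2-methyl-5-oxopentyl]-1,2-dioxolan-3-yl}acetate; 19 1-phenyl-5-{[(4E)-5-phenylpent-4-en-1-yl]sulfonyl}-1H-tetrazole
Product: 21 methyl 2-{(3R,5R)-3,5-dimethyl-5-[(2R,5E,9E)-2-methyl-10-phenyldeca-5,9-dien-1-yl]-1,2-dioxolan-3-yl}acetate, via potassium sulfonyl carbanion 20 (not isolated)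
Conditions: 19 (1.3 equiv), KN(SiMe3)2 (1.25 equiv), DME, −60 °C, 30 min; then 14, −60 °C → rt; NH4Cl aq; AgNO3-impregnated silica if needed
Reagents that add atoms: none
Why: Julia–Kocienski olefination, in which the pre-formed carbanion 20 adds to the aldehyde and Smiles rearrangement with loss of SO2 and the tetrazololate gives the C10=C11 alkene, mainly 10E through the open transition state favoured by potassium in DME, while pre-metalation keeps free amide base away from the β-peroxy ester.

Step 13
Reactants: 21 methyl 2-{(3R,5R)-3,5-dimethyl-5-[(2R,5E,9E)-2-methyl-10-phenyldeca-5,9-dien-1-yl]-1,2-dioxolan-3-yl}acetate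
Product: 22 2-{(3R,5R)-3,5-dimethyl-5-[(2R,5E,9E)-2-methyl-10-phenyldeca-5,9-dien-1-yl]-1,2-dioxolan-3-yl}acetic acid
Conditions: LiOH·H2O (3 equiv), THF/H2O (3:1), 0 °C → rt; then 0.5 M HCl to pH 3, 0 °C
Reagents that add atoms: lithium hydroxide (hydroxide oxygen), [Li+].[OH-]
Why: Saponification of the methyl ester by acyl–oxygen cleavage with LiOH at low temperature, mild enough that the β-peroxy carboxylate should not open by E1cB elimination, and no stereocentre is α to the carbonyl group.

## Compound list

1 | (E)-pent-3-en-2-one | C/C=C/C(C)=O | starting material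
2 | (3-bromopropoxy)(tert-butyl)dimethylsilane | BrCCCO[Si](C)(C)C(C)(C)C | starting material
3 | bromo{3-[(tert-butyldimethylsilyl)oxy]propyl}magnesium | Br[Mg]CCCO[Si](C)(C)C(C)(C)C | intermediate
4 | (4R)-7-[(tert-butyldimethylsilyl)oxy]-4-methylheptan-2-one | C[C@H](CCCO[Si](C)(C)C(C)(C)C)CC(C)=O | intermediate
5 | tert-butyl{[(4R)-7-methoxy-4,6-dimethylhept-6-en-1-yl]oxy}dimethylsilane (E/Z mixture) | C[C@H](CCCO[Si](C)(C)C(C)(C)C)CC(C)=COC | intermediate
6 | (4R)-7-[(tert-butyldimethylsilyl)oxy]-4-methylheptan-2-one O-oxide (carbonyl oxide) | C[C@H](CCCO[Si](C)(C)C(C)(C)C)CC(C)=[O+][O-] | intermediate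
7 | tert-butyl{[(4R)-6-hydroperoxy-6-methoxy-4-methylheptyl]oxy}dimethylsilane (both ketal epimers) | C[C@H](CCCO[Si](C)(C)C(C)(C)C)CC(C)(OC)OO | intermediate
8 | tert-butyl{[(4R)-6-methoxy-4-methyl-6-(triethylsilylperoxy)heptyl]oxy}dimethylsilane (both ketal epimers) | C[C@H](CCCO[Si](C)(C)C(C)(C)C)CC(C)(OC)OO[Si](CC)(CC)CC | intermediate
9 | methyl 3-methylbut-3-enoate | C=C(C)CC(=O)OC | starting material
10 | {(4R)-7-[(tert-butyldimethylsilyl)oxy]-4-methylheptan-2-ylidene}(triethylsilyloxy)oxonium (C5 peroxycarbenium ion) | C[C@H](CCCO[Si](C)(C)C(C)(C)C)CC(C)=[O+]O[Si](CC)(CC)CC | intermediate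
11 | methyl (7R)-10-[(tert-butyldimethylsilyl)oxy]-3,5,7-trimethyl-5-(triethylsilylperoxy)decanoate C3 cation (both C5 epimers) | C[C@H](CCCO[Si](C)(C)C(C)(C)C)CC(C)(C[C+](C)CC(=O)OC)OO[Si](CC)(CC)CC | intermediate
12 | methyl 2-[(3R,5R)-5-{(2R)-5-[(tert-butyldimethylsilyl)oxy]-2-methylpentyl}-3,5-dimethyl-1,2-dioxolan-3-yl]acetate | C[C@H](CCCO[Si](C)(C)C(C)(C)C)C[C@]1(C)C[C@](C)(CC(=O)OC)OO1 | intermediate
13 | methyl 2-{(3R,5R)-5-[(2R)-5-hydroxy-2-methylpentyl]-3,5-dimethyl-1,2-dioxolan-3-yl}acetate | C[C@H](CCCO)C[C@]1(C)C[C@](C)(CC(=O)OC)OO1 | intermediate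
14 | methyl 2-{(3R,5R)-3,5-dimethyl-5-[(2R)-2-methyl-5-oxopentyl]-1,2-dioxolan-3-yl}acetate | C[C@H](CCC=O)C[C@]1(C)C[C@](C)(CC(=O)OC)OO1 | intermediate
15 | 1-phenylprop-2-en-1-ol (racemic) | C=CC(O)c1ccccc1 | starting material
16 | ethyl (4E)-5-phenylpent-4-enoate | CCOC(=O)CC/C=C/c1ccccc1 | intermediate
17 | (4E)-5-phenylpent-4-en-1-ol | OCCC/C=C/c1ccccc1 | intermediate
18 | 1-phenyl-5-{[(4E)-5-phenylpent-4-en-1-yl]sulfanyl}-1H-tetrazole | C(CC/C=C/c1ccccc1)Sc1nnnn1-c1ccccc1 | intermediate
19 | 1-phenyl-5-{[(4E)-5-phenylpent-4-en-1-yl]sulfonyl}-1H-tetrazole | O=S(=O)(CCC/C=C/c1ccccc1)c1nnnn1-c1ccccc1 | intermediate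
20 | potassium (4E)-5-phenyl-1-[(1-phenyl-1H-tetrazol-5-yl)sulfonyl]pent-4-en-1-ide | [K+].O=S(=O)([CH-]CC/C=C/c1ccccc1)c1nnnn1-c1ccccc1 | intermediate
21 | methyl 2-{(3R,5R)-3,5-dimethyl-5-[(2R,5E,9E)-2-methyl-10-phenyldeca-5,9-dien-1-yl]-1,2-dioxolan-3-yl}acetate | C[C@H](CC/C=C/CC/C=C/c1ccccc1)C[C@]1(C)C[C@](C)(CC(=O)OC)OO1 | intermediate
22 | 2-{(3R,5R)-3,5-dimethyl-5-[(2R,5E,9E)-2-methyl-10-phenyldeca-5,9-dien-1-yl]-1,2-dioxolan-3-yl}acetic acid | C[C@H](CC/C=C/CC/C=C/c1ccccc1)C[C@]1(C)C[C@](C)(CC(=O)O)OO1 | target

## Step count and risks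

Total step count: 13. Longest linear sequence: 9 steps (steps 1–7, 12 and 13); the sulfone branch (steps 8–11) joins at step 12.

Steps most likely to fail:

1. Step 5. Capture of the peroxycarbenium ion by an alkene that the ester deactivates and that ties up the Lewis acid may be too slow, so that the ion fragments by migration to oxygen or loses an α-proton. The tertiary cation may also lose a proton before the ring closes, and the two new centres may form with almost no facial preference, which spreads the material over four isomers.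
Fallback, from 8 back to 12: the ring is assembled by two peroxycarbenium additions to strongly nucleophilic silyl enol ethers in place of one annulation.
   - Compound 8 is treated with 2-(trimethylsilyloxy)propene and catalytic Me3SiOTf in CH2Cl2 at −78 °C, which should give (6R)-9-[(tert-butyldimethylsilyl)oxy]-4,6-dimethyl-4-(triethylsilylperoxy)nonan-2-one F1 (bond C4–C5, both C5 epimers).
   - The labile peroxide silyl group is removed selectively (Bu4NF buffered with AcOH, THF, −20 °C). The freed hydroperoxide should close onto the ketone to give the hemiketal 5-{(2R)-5-[(tert-butyldimethylsilyl)oxy]-2-methylpentyl}-3,5-dimethyl-1,2-dioxolan-3-ol F2.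
   - MeOH, HC(OMe)3 and catalytic pyridinium p-toluenesulfonate at 0 °C convert F2 into tert-butyl{[(4R)-5-(3-methoxy-3,5-dimethyl-1,2-dioxolan-5-yl)-4-methylpentyl]oxy}dimethylsilane F3.
   - Ionisation of F3 with Me3SiOTf in the presence of 1-methoxy-1-(trimethylsilyloxy)ethene forms the C2–C3 bond on the cyclic peroxycarbenium ion and should give 12 with its isomers, separated as in step 5.
   - This detour answers the reactivity problem; the stereochemical problem stays and is again solved by separation.

2. Step 12. The ester may be deprotonated at C2 by the carbanion or by residual base, followed by E1cB opening of the dioxolane. The metalated sulfone may also self-condense, and E selectivity may be incomplete for two unbranched partners.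
Fallback, from 13 to 22: the ester is removed before the olefination, so that the carboxylate protects C2 from deprotonation.
   - Alcohol 13 is saponified (LiOH, THF/H2O, 0 °C) to 2-{(3R,5R)-5-[(2R)-5-hydroxy-2-methylpentyl]-3,5-dimethyl-1,2-dioxolan-3-yl}acetic acid F4.
   - Dess–Martin oxidation gives 2-{(3R,5R)-3,5-dimethyl-5-[(2R)-2-methyl-5-oxopentyl]-1,2-dioxolan-3-yl}acetic acid F5.
   - F5 is added to about 2.5 equivalents of carbanion 20 in DME at −60 °C; the first equivalent forms the potassium carboxylate and the rest olefinates the aldehyde. Acidic work-up should give 22 directly, with any 10Z isomer removed on AgNO3-impregnated silica.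

3. Step 1. Enantioselectivity may be incomplete, or uncatalysed 1,4- and 1,2-addition of the functionalised Grignard reagent may compete; either would carry the C7 epimer through the whole route.
Fallback, from 2 (through Grignard reagent 3) back to 4: the stereocentre is set by an auxiliary, with diastereomers that can be separated.
   - Reagent 3 is added with CuBr·SMe2 in THF/Me2S at −78 → −20 °C to commercial (4R)-3-[(2E)-but-2-enoyl]-4-phenyl-1,3-oxazolidin-2-one. Addition anti to the phenyl group in the chelated s-cis conformer should give (4R)-3-{(3R)-6-[(tert-butyldimethylsilyl)oxy]-3-methylhexanoyl}-4-phenyl-1,3-oxazolidin-2-one F6, purified to a single diastereomer.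
   - MeNHOMe·HCl and AlMe3 in CH2Cl2 convert F6 into (3R)-6-[(tert-butyldimethylsilyl)oxy]-N-methoxy-N,3-dimethylhexanamide F7.
   - MeMgBr in THF at 0 °C then gives ketone 4.

## Further compounds

F1 | step 5 | (6R)-9-[(tert-butyldimethylsilyl)oxy]-4,6-dimethyl-4-(triethylsilylperoxy)nonan-2-one | C[C@H](CCCO[Si](C)(C)C(C)(C)C)CC(C)(CC(C)=O)OO[Si](CC)(CC)CC
F2 | step 5 | 5-{(2R)-5-[(tert-butyldimethylsilyl)oxy]-2-methylpentyl}-3,5-dimethyl-1,2-dioxolan-3-ol | C[C@H](CCCO[Si](C)(C)C(C)(C)C)CC1(C)CC(C)(O)OO1
F3 | step 5 | tert-butyl{[(4R)-5-(3-methoxy-3,5-dimethyl-1,2-dioxolan-5-yl)-4-methylpentyl]oxy}dimethylsilane | C[C@H](CCCO[Si](C)(C)C(C)(C)C)CC1(C)CC(C)(OC)OO1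
F4 | step 12 | 2-{(3R,5R)-5-[(2R)-5-hydroxy-2-methylpentyl]-3,5-dimethyl-1,2-dioxolan-3-yl}acetic acid | C[C@H](CCCO)C[C@]1(C)C[C@](C)(CC(=O)O)OO1
F5 | step 12 | 2-{(3R,5R)-3,5-dimethyl-5-[(2R)-2-methyl-5-oxopentyl]-1,2-dioxolan-3-yl}acetic acid | C[C@H](CCC=O)C[C@]1(C)C[C@](C)(CC(=O)O)OO1
F6 | step 1 | (4R)-3-{(3R)-6-[(tert-butyldimethylsilyl)oxy]-3-methylhexanoyl}-4-phenyl-1,3-oxazolidin-2-one | C[C@H](CCCO[Si](C)(C)C(C)(C)C)CC(=O)N1[C@H](c2ccccc2)COC1=O
F7 | step 1 | (3R)-6-[(tert-butyldimethylsilyl)oxy]-N-methoxy-N,3-dimethylhexanamide | C[C@H](CCCO[Si](C)(C)C(C)(C)C)CC(=O)N(C)OC
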